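**Retrosynthetic overview**
1. Sceptrin (22) ⇒ twofold N-acylation of the C2-symmetric tetraamine 19 with pyrrole 20; both 2-aminoimidazole rings ⇒ bis(chloromethyl ketone) 16 + N-Boc-guanidine; 16 ⇒ all-trans diester 14.
2. 14 ⇒ bicyclic N-Boc lactam 12 by one ethanolysis with double epimerisation (thermodynamic funnel to the all-trans cyclobutane).
3. 12 ⇒ acyclic imide 10 by an enantioselective intramolecular [2+2] photocycloaddition that makes both bonds between an imidazole-bearing and an aminomethyl-bearing ring carbon; ring order: temporary pyrrolidinone (5-exo), cyclobutane, then both imidazoles at once in step 9.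
4. Enabling feature: in the target each imidazole C5 (kept at acyl oxidation level) and the amide nitrogen on the neighbouring ring carbon are 1,5-related (N–CH2–C(ring)–C(ring)–C5), so they can be tied as an imide N–C(=O) tether built only from target atoms; the imidazole-bearing ring carbons stay α to a carbonyl until step 9 and are epimerisable, so only the two CH2N-bearing carbons must be set.
5. 10 ⇒ bis-Boc (E)-but-2-ene-1,4-diamine 3 + fumaric acid half-pyrazolide 7 (the pyrazolide is the two-point binding site for the chiral catalyst).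

Key step: step 5

Assumption: 1, 4, 5, 17 and 20 are taken as commercially available; the Boc group delivered by 17 is drawn on ring nitrogen N1 of each imidazole in 18, and its exact position is immaterial because it is removed in step 10.

**Step 1**
Reactants: 1 (2E)-but-2-ene-1,4-diamine dihydrochloride
Product: 3 di-tert-butyl (2E)-but-2-ene-1,4-diyldicarbamate, via free diamine 2 (not isolated)
Conditions: Boc2O (2.2 equiv), NaOH (2.0 equiv), 1,4-dioxane/H2O, 0 °C to rt
Reagents that add atoms: di-tert-butyl dicarbonate, CC(C)(C)OC(=O)OC(=O)OC(C)(C)C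
Why: NaOH frees the diamine 2 and both primary amines are carbamoylated by Boc2O (standard N-Boc protection); the E-alkene is untouched and no stereocenter is involved.

**Step 2**
Reactants: 4 (2E)-4-tert-butoxy-4-oxobut-2-enoic acid; 5 3,5-dimethyl-1H-pyrazole
Product: 6 tert-butyl (2E)-4-(3,5-dimethyl-1H-pyrazol-1-yl)-4-oxobut-2-enoate
Conditions: DCC (1.1 equiv), DMAP (cat.), CH2Cl2, 0 °C to rt
Reagents that add atoms: none
Why: Carbodiimide-mediated (Steglich-type) N-acylation of the pyrazole N–H by the free carboxyl group should give the N-acylpyrazole that later binds the catalyst, with the E-alkene and the tert-butyl ester unchanged.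

**Step 3**
Reactants: 6 tert-butyl (2E)-4-(3,5-dimethyl-1H-pyrazol-1-yl)-4-oxobut-2-enoate
Product: 7 (2E)-4-(3,5-dimethyl-1H-pyrazol-1-yl)-4-oxobut-2-enoic acid
Conditions: TFA, CH2Cl2, rt
Reagents that add atoms: none
Why: Acidolysis of the tert-butyl ester (loss of 2-methylpropene) should leave the acid-stable N-acylpyrazole and the E-alkene intact.

**Step 4**
Reactants: 7 (2E)-4-(3,5-dimethyl-1H-pyrazol-1-yl)-4-oxobut-2-enoic acid; 3 di-tert-butyl (2E)-but-2-ene-1,4-diyldicarbamate
Product: 10 tert-butyl N-[(2E)-4-[(tert-butoxycarbonyl)amino]but-2-en-1-yl]-N-[(2E)-4-(3,5-dimethyl-1H-pyrazol-1-yl)-4-oxobut-2-enoyl]carbamate, via acid chloride 8 (not isolated), via lithium carbamate 9 (not isolated)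
Conditions: (COCl)2, DMF (cat.), CH2Cl2, 0 °C to rt, evaporate; 3 (3 equiv), n-BuLi (1 equiv), THF, −78 °C; then 8, −78 to −40 °C; excess 3 recovered
Reagents that add atoms: none
Why: N-Acylation of a lithiated carbamate by an acid chloride (imide formation) should be selective because the acid chloride is far more electrophilic than the N-acylpyrazole, and the threefold excess of 3 over n-BuLi keeps the reaction at mono-acylation.

**Step 5**
Reactants: 10 tert-butyl N-[(2E)-4-[(tert-butoxycarbonyl)amino]but-2-en-1-yl]-N-[(2E)-4-(3,5-dimethyl-1H-pyrazol-1-yl)-4-oxobut-2-enoyl]carbamate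
Product: 12 tert-butyl (1R,5R,6R,7R)-6-{[(tert-butoxycarbonyl)amino]methyl}-7-(3,5-dimethyl-1H-pyrazole-1-carbonyl)-2-oxo-3-azabicyclo[3.2.0]heptane-3-carboxylate, via triplet 1,4-diradical 11 (not isolated)
Conditions: [Rh(C17H16NS)2(MeCN)2]PF6 (4 mol%, using the enantiomer that gives (1R,5R,6R,7R)-12; C17H16NS = cyclometalated 5-tert-butyl-2-phenylbenzothiazole), acetone (0.02 M), blue LEDs (420–450 nm), rt, N2
Reagents that add atoms: none
Why: Proposed new method: the N-acylpyrazole of 10 should displace both MeCN ligands and chelate (N,O) the Lewis-acidic trivalent rhodium centre, only this complex absorbs the blue light, and its triplet adds through the enone β-carbon (the carbon α to the imide carbonyl) to the proximal carbon of the tethered alkene to give the triplet 1,4-diradical 11, which closes after intersystem crossing. The closest known reaction type is the chiral-at-rhodium Lewis acid-catalysed visible-light [2+2] photocycloaddition of α,β-unsaturated N-acylpyrazoles and 2-acylimidazoles with alkenes, run here intramolecularly in the manner of sensitised [2+2] reactions of N-allyl acrylamides. The pyrrolidinone ring closes 5-exo-trig (rule of five) and the cyclobutane by radical–radical recombination of 11, giving the straight, necessarily cis-fused 3-azabicyclo[3.2.0]heptan-2-one. C1 is set in the first bond formation from the enone face left open by the tert-butyl group of a cyclometalated ligand, C5 is tied to C1 by the cis ring fusion, C6 is set in the recombination with its CH2NHBoc group on the convex face (trans to the ring CH2), and C7 is expected exo (trans to the C1 carbonyl, as in the E-acceptor) but is not needed. The step needs only the absolute configuration at C5 and C6, the two carbons that cannot be epimerised later, and the short imide tether secures it by relaying the catalyst-controlled face at C1; E/Z isomerisation of the acceptor under irradiation and any epimer at C1 or C7 (both α to a carbonyl) converge in step 6.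

**Step 6**
Reactants: 12 tert-butyl (1R,5R,6R,7R)-6-{[(tert-butoxycarbonyl)amino]methyl}-7-(3,5-dimethyl-1H-pyrazole-1-carbonyl)-2-oxo-3-azabicyclo[3.2.0]heptane-3-carboxylate
Product: 14 diethyl (1S,2S,3R,4R)-3,4-bis{[(tert-butoxycarbonyl)amino]methyl}cyclobutane-1,2-dicarboxylate, via cis-configured diester 13 (not isolated)
Conditions: NaOEt (0.3 equiv), EtOH, 0 to 50 °C
Reagents that add atoms: ethanol, CCO
Why: Ethoxide should open the N-Boc-activated lactam at the ring carbonyl and transesterify the N-acylpyrazole (acyl substitution), and reversible enolisation then epimerises both ester-bearing carbons of 13 to the all-trans diester, the thermodynamic isomer with four pseudo-equatorial substituents, while the two CH2NHBoc-bearing stereocenters cannot enolise and keep the configuration set in step 5.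

**Step 7**
Reactants: 14 diethyl (1S,2S,3R,4R)-3,4-bis{[(tert-butoxycarbonyl)amino]methyl}cyclobutane-1,2-dicarboxylate
Product: 15 di-tert-butyl {[(1R,2R,3S,4S)-3,4-bis{2-[dimethyl(oxo)-λ6-sulfanylidene]acetyl}cyclobutane-1,2-diyl]bis(methylene)}dicarbamate
Conditions: Me3S(O)I (6 equiv), KOtBu (6 equiv), THF, reflux; then 14, rt to 60 °C
Reagents that add atoms: trimethylsulfoxonium iodide, C[S+](C)(C)=O.[I-]
Why: Acyl substitution of each ester by dimethylsulfoxonium methylide should give the stabilised β-keto sulfoxonium ylide (a known diazomethane-free ester homologation), the ylide being too weak a base to disturb the carbamate N–H groups and the all-trans configuration already being the stable one.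

**Step 8**
Reactants: 15 di-tert-butyl {[(1R,2R,3S,4S)-3,4-bis{2-[dimethyl(oxo)-λ6-sulfanylidene]acetyl}cyclobutane-1,2-diyl]bis(methylene)}dicarbamate
Product: 16 di-tert-butyl {[(1R,2R,3S,4S)-3,4-bis(chloroacetyl)cyclobutane-1,2-diyl]bis(methylene)}dicarbamate
Conditions: HCl (4 M in 1,4-dioxane, 2.1 equiv), THF, 0 to 60 °C
Reagents that add atoms: hydrogen chloride, Cl
Why: Protonation of each ylide carbon followed by SN2 displacement of dimethyl sulfoxide by chloride should give the chloromethyl ketone, and because the stoichiometric HCl is consumed by the basic ylide the Boc groups should survive.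

**Step 9**
Reactants: 16 di-tert-butyl {[(1R,2R,3S,4S)-3,4-bis(chloroacetyl)cyclobutane-1,2-diyl]bis(methylene)}dicarbamate; 17 N-Boc-guanidine (tert-butyl carbamimidoylcarbamate)
Product: 18 di-tert-butyl 4,4'-[(1S,2S,3R,4R)-3,4-bis{[(tert-butoxycarbonyl)amino]methyl}cyclobutane-1,2-diyl]bis(2-amino-1H-imidazole-1-carboxylate)
Conditions: 17 (6 equiv), NaI (0.2 equiv), DMF, rt
Reagents that add atoms: none
Why: Condensation of an α-haloketone with N-Boc-guanidine (N-alkylation, then cyclodehydration onto the ketone) should build both 2-aminoimidazole rings on the former ketone carbons, the excess guanidine taking up the HCl, after which the imidazole-bearing ring carbons are no longer epimerisable.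

**Step 10**
Reactants: 18 di-tert-butyl 4,4'-[(1S,2S,3R,4R)-3,4-bis{[(tert-butoxycarbonyl)amino]methyl}cyclobutane-1,2-diyl]bis(2-amino-1H-imidazole-1-carboxylate)
Product: 19 4,4'-[(1S,2S,3R,4R)-3,4-bis(aminomethyl)cyclobutane-1,2-diyl]bis(1H-imidazol-2-amine) tetrahydrochloride
Conditions: HCl (4 M in 1,4-dioxane), MeOH, 0 °C to rt
Reagents that add atoms: hydrogen chloride, Cl
Why: Acidolysis should remove all four Boc groups (two carbamates, two imidazole N-carboxylates) as 2-methylpropene and CO2 and deliver the tetraamine as its stable tetrahydrochloride.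

**Step 11**
Reactants: 19 4,4'-[(1S,2S,3R,4R)-3,4-bis(aminomethyl)cyclobutane-1,2-diyl]bis(1H-imidazol-2-amine) tetrahydrochloride; 20 1-(4-bromo-1H-pyrrol-2-yl)-2,2,2-trichloroethan-1-one
Product: 22 sceptrin (N,N'-{[(1R,2R,3S,4S)-3,4-bis(2-amino-1H-imidazol-5-yl)cyclobutane-1,2-diyl]bis(methylene)}bis(4-bromo-1H-pyrrole-2-carboxamide)), via free tetraamine 21 (not isolated)
Conditions: 20 (2.1 equiv), Na2CO3 (4.5 equiv), DMF, rt
Reagents that add atoms: none
Why: Haloform-type acyl transfer from the trichloromethyl ketone (chloroform as leaving group) should acylate the two primary alkylamines of 21 chemoselectively, since the 2-aminoimidazole nitrogens are much weaker nucleophiles, and no stereocenter is touched.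

**Compound list**
1 | (2E)-but-2-ene-1,4-diamine dihydrochloride | NC/C=C/CN.Cl.Cl | starting material
2 | (2E)-but-2-ene-1,4-diamine (free base, not isolated) | NC/C=C/CN | intermediate
3 | di-tert-butyl (2E)-but-2-ene-1,4-diyldicarbamate | CC(C)(C)OC(=O)NC/C=C/CNC(=O)OC(C)(C)C | intermediate
4 | (2E)-4-tert-butoxy-4-oxobut-2-enoic acid (mono-tert-butyl fumarate) | CC(C)(C)OC(=O)/C=C/C(=O)O | starting material
5 | 3,5-dimethyl-1H-pyrazole | Cc1cc(C)[nH]n1 | starting material
6 | tert-butyl (2E)-4-(3,5-dimethyl-1H-pyrazol-1-yl)-4-oxobut-2-enoate | Cc1cc(C)n(n1)C(=O)/C=C/C(=O)OC(C)(C)C | intermediate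
7 | (2E)-4-(3,5-dimethyl-1H-pyrazol-1-yl)-4-oxobut-2-enoic acid | Cc1cc(C)n(n1)C(=O)/C=C/C(=O)O | intermediate
8 | (2E)-4-(3,5-dimethyl-1H-pyrazol-1-yl)-4-oxobut-2-enoyl chloride (not isolated) | Cc1cc(C)n(n1)C(=O)/C=C/C(=O)Cl | intermediate
9 | mono-N-lithio derivative of 3 (lithium carbamate, not isolated) | CC(C)(C)OC(=O)[N-]C/C=C/CNC(=O)OC(C)(C)C.[Li+] | intermediate
10 | tert-butyl N-[(2E)-4-[(tert-butoxycarbonyl)amino]but-2-en-1-yl]-N-[(2E)-4-(3,5-dimethyl-1H-pyrazol-1-yl)-4-oxobut-2-enoyl]carbamate | Cc1cc(C)n(n1)C(=O)/C=C/C(=O)N(C/C=C/CNC(=O)OC(C)(C)C)C(=O)OC(C)(C)C | intermediate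
11 | triplet 1,4-diradical: cis-3,4-disubstituted N-Boc-2-oxopyrrolidine with radical centres on the CH bearing the pyrazolylcarbonyl group (at C3) and the CH bearing CH2NHBoc (at C4); rhodium-bound in the flask, drawn metal-free (not isolated) | Cc1cc(C)n(n1)C(=O)[CH][C@@H]1C(=O)N(C(=O)OC(C)(C)C)C[C@@H]1[CH]CNC(=O)OC(C)(C)C | intermediate
12 | tert-butyl (1R,5R,6R,7R)-6-{[(tert-butoxycarbonyl)amino]methyl}-7-(3,5-dimethyl-1H-pyrazole-1-carbonyl)-2-oxo-3-azabicyclo[3.2.0]heptane-3-carboxylate (cis-fused, 6-exo, 7-exo) | Cc1cc(C)n(n1)C(=O)[C@H]1[C@@H]2C(=O)N(C(=O)OC(C)(C)C)C[C@@H]2[C@H]1CNC(=O)OC(C)(C)C | intermediate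
13 | diethyl (1R,2R,3R,4R)-3,4-bis{[(tert-butoxycarbonyl)amino]methyl}cyclobutane-1,2-dicarboxylate (each ester cis to its neighbouring CH2NHBoc; not isolated) | CCOC(=O)[C@H]1[C@H](C(=O)OCC)[C@H](CNC(=O)OC(C)(C)C)[C@H]1CNC(=O)OC(C)(C)C | intermediate
14 | diethyl (1S,2S,3R,4R)-3,4-bis{[(tert-butoxycarbonyl)amino]methyl}cyclobutane-1,2-dicarboxylate (all-trans) | CCOC(=O)[C@H]1[C@H](CNC(=O)OC(C)(C)C)[C@@H](CNC(=O)OC(C)(C)C)[C@@H]1C(=O)OCC | intermediate
15 | di-tert-butyl {[(1R,2R,3S,4S)-3,4-bis{2-[dimethyl(oxo)-λ6-sulfanylidene]acetyl}cyclobutane-1,2-diyl]bis(methylene)}dicarbamate | CS(C)(=O)=CC(=O)[C@H]1[C@H](CNC(=O)OC(C)(C)C)[C@@H](CNC(=O)OC(C)(C)C)[C@@H]1C(=O)C=S(C)(C)=O | intermediate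
16 | di-tert-butyl {[(1R,2R,3S,4S)-3,4-bis(chloroacetyl)cyclobutane-1,2-diyl]bis(methylene)}dicarbamate | ClCC(=O)[C@H]1[C@H](CNC(=O)OC(C)(C)C)[C@@H](CNC(=O)OC(C)(C)C)[C@@H]1C(=O)CCl | intermediate
17 | N-Boc-guanidine (tert-butyl carbamimidoylcarbamate) | CC(C)(C)OC(=O)NC(N)=N | starting material
18 | di-tert-butyl 4,4'-[(1S,2S,3R,4R)-3,4-bis{[(tert-butoxycarbonyl)amino]methyl}cyclobutane-1,2-diyl]bis(2-amino-1H-imidazole-1-carboxylate) | CC(C)(C)OC(=O)n1cc(nc1N)[C@H]2[C@H](CNC(=O)OC(C)(C)C)[C@@H](CNC(=O)OC(C)(C)C)[C@@H]2c3cn(C(=O)OC(C)(C)C)c(N)n3 | intermediate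
19 | 4,4'-[(1S,2S,3R,4R)-3,4-bis(aminomethyl)cyclobutane-1,2-diyl]bis(1H-imidazol-2-amine) tetrahydrochloride | Nc1ncc([C@H]2[C@H](CN)[C@@H](CN)[C@@H]2c2cnc(N)[nH]2)[nH]1.Cl.Cl.Cl.Cl | intermediate
20 | 1-(4-bromo-1H-pyrrol-2-yl)-2,2,2-trichloroethan-1-one | O=C(c1cc(Br)c[nH]1)C(Cl)(Cl)Cl | starting material
21 | 4,4'-[(1S,2S,3R,4R)-3,4-bis(aminomethyl)cyclobutane-1,2-diyl]bis(1H-imidazol-2-amine) (free base, not isolated) | Nc1ncc([C@H]2[C@H](CN)[C@@H](CN)[C@@H]2c2cnc(N)[nH]2)[nH]1 | intermediate
22 | sceptrin, N,N'-{[(1R,2R,3S,4S)-3,4-bis(2-amino-1H-imidazol-5-yl)cyclobutane-1,2-diyl]bis(methylene)}bis(4-bromo-1H-pyrrole-2-carboxamide) | Nc1ncc([C@H]2[C@H](CNC(=O)c3cc(Br)c[nH]3)[C@@H](CNC(=O)c3cc(Br)c[nH]3)[C@@H]2c2cnc(N)[nH]2)[nH]1 | target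

**Step count and risks**
Total steps: 11. Longest linear sequence: 10 steps (steps 2 to 11, from 4 to 22); the other branch is step 1.

Steps most likely to fail:

Step 5 (Proposed new method). What may go wrong: insufficient discrimination of the two enone faces in the first C–C bond formation, loss of the convex-face preference at C6 during diradical recombination, or product inhibition of the catalyst. The sense of induction is not assigned in advance. Fallback with known chemistry, setting out from 10: 10 is irradiated at 405 nm with thioxanthone as an achiral triplet sensitiser (a known sensitised intramolecular enone–alkene [2+2] of the N-allyl acrylamide type) to give the racemic lactam rac-12 F1. Ethanolysis and epimerisation under the conditions of step 6 then give the racemic all-trans diester rac-14 F2. Its enantiomers are separated by preparative chromatography on a chiral stationary phase (amylose tris(3,5-dimethylphenylcarbamate)), which returns to the route at 14.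

Step 9. What may go wrong: low conversion in the twofold annulation, over-alkylation of the guanidine, or base-induced decomposition of the chloromethyl ketones. Fallback, setting out from 16: both chlorides are displaced with sodium diformylamide, NaN(CHO)2, in MeCN to give the bis(diformylamino) ketone di-tert-butyl {[(1R,2R,3S,4S)-3,4-bis[(diformylamino)acetyl]cyclobutane-1,2-diyl]bis(methylene)}dicarbamate F3. HCl in MeOH removes the formyl and Boc groups to give the bis(α-amino ketone) 1,1'-[(1S,2S,3R,4R)-3,4-bis(aminomethyl)cyclobutane-1,2-diyl]bis(2-aminoethan-1-one) tetrahydrochloride F4. Condensation with cyanamide (N#CN, water, pH about 4.5, 95 °C; the classical α-amino ketone route to 2-aminoimidazoles) closes both rings and returns to the route at 19.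

Step 7. What may go wrong: incomplete twofold acyl substitution at the hindered diester, or consumption of the ylide by competing deprotonation. Fallback, setting out from 14: both esters are converted with N,O-dimethylhydroxylamine hydrochloride and iPrMgCl (THF, −20 °C) into the bis(N-methoxy-N-methylamide) di-tert-butyl {[(1R,2R,3S,4S)-3,4-bis[methoxy(methyl)carbamoyl]cyclobutane-1,2-diyl]bis(methylene)}dicarbamate F5. Chloromethyllithium, generated in situ from ICH2Cl and MeLi·LiBr at −78 °C (extra equivalents for the two N–H groups), adds once to each amide, and acidic work-up of the stable tetrahedral chelate gives the chloromethyl ketones directly, returning to the route at 16.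

**Further compounds**
F1 | step 5 | racemic 12, tert-butyl (1RS,5RS,6RS,7RS)-6-{[(tert-butoxycarbonyl)amino]methyl}-7-(3,5-dimethyl-1H-pyrazole-1-carbonyl)-2-oxo-3-azabicyclo[3.2.0]heptane-3-carboxylate (1:1 mixture of enantiomers) | Cc1cc(C)n(n1)C(=O)[C@H]1[C@@H]2C(=O)N(C(=O)OC(C)(C)C)C[C@@H]2[C@H]1CNC(=O)OC(C)(C)C.Cc1cc(C)n(n1)C(=O)[C@@H]1[C@H]2C(=O)N(C(=O)OC(C)(C)C)C[C@H]2[C@@H]1CNC(=O)OC(C)(C)C
F2 | step 5 | racemic 14, diethyl (1RS,2RS,3SR,4SR)-3,4-bis{[(tert-butoxycarbonyl)amino]methyl}cyclobutane-1,2-dicarboxylate (1:1 mixture of enantiomers) | CCOC(=O)[C@H]1[C@H](CNC(=O)OC(C)(C)C)[C@@H](CNC(=O)OC(C)(C)C)[C@@H]1C(=O)OCC.CCOC(=O)[C@@H]1[C@@H](CNC(=O)OC(C)(C)C)[C@H](CNC(=O)OC(C)(C)C)[C@H]1C(=O)OCC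
F3 | step 9 | di-tert-butyl {[(1R,2R,3S,4S)-3,4-bis[(diformylamino)acetyl]cyclobutane-1,2-diyl]bis(methylene)}dicarbamate | O=CN(C=O)CC(=O)[C@H]1[C@H](CNC(=O)OC(C)(C)C)[C@@H](CNC(=O)OC(C)(C)C)[C@@H]1C(=O)CN(C=O)C=O
F4 | step 9 | 1,1'-[(1S,2S,3R,4R)-3,4-bis(aminomethyl)cyclobutane-1,2-diyl]bis(2-aminoethan-1-one) tetrahydrochloride | NCC(=O)[C@H]1[C@H](CN)[C@@H](CN)[C@@H]1C(=O)CN.Cl.Cl.Cl.Cl
F5 | step 7 | di-tert-butyl {[(1R,2R,3S,4S)-3,4-bis[methoxy(methyl)carbamoyl]cyclobutane-1,2-diyl]bis(methylene)}dicarbamate | CON(C)C(=O)[C@H]1[C@H](CNC(=O)OC(C)(C)C)[C@@H](CNC(=O)OC(C)(C)C)[C@@H]1C(=O)N(C)OC
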